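A direct plan would buy ring A as 2,5-dimethoxyphenol A1, attach a benzyloxyacetyl group next to the phenol oxygen by directed ortho-lithiation to reach ketone A2, and close ring C by Allan–Robinson condensation with 4-methoxybenzoic anhydride A3 to give the 5,8-dimethoxyflavone A4.
The missing oxygens at C6 and C7 would then come by way of quinone A5 (oxidative demethylation), two rounds of hydrogen chloride addition and re-oxidation, and exchange of both chlorides for methoxy groups to give dimethoxyquinone A6, followed by reduction to hydroquinone A7, methylation of O8 and debenzylation.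
Weak point 1: the quinone detour from A4 to A7, six redox and substitution operations that would form no C–C bond and would only place two methoxy groups on a ring bought with the wrong pattern.
Weak point 2: the chloride-for-methoxide exchange that would give A6, run late on a base-sensitive chromene-trione whose pyranone carbons C2 and C8a are also electrophilic.
Weak point 3: the single methylation of the air-sensitive hydroquinone A7, in which only the C5–OH···O=C4 chelate would tell the two hydroxyls apart.

**Retrosynthetic overview**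
Ring A (C4a, C5, C6, C7, C8, C8a) carries oxygen on five of its six carbons; C5, C6, C7 and C8 with their four oxygens are the four carbons of dimethyl squarate.
Disconnections: C4a–C5 (key step, thermal 4π opening and 6π closure of a pyranonyl cyclobutenone) and C8–C8a (addition of a C6-lithiated 4-pyranone to the squarate; the methylated adduct oxygen becomes the 8-OMe).
Ring order: ring C first, as a 2-aryl-3-hydroxy-4-pyranone made from 3-bromofuran and 4-methoxybenzaldehyde by Achmatowicz ring expansion (ring B comes with the aldehyde); ring A last, by benzannulation.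
The ring construction itself puts 5-OH, 6-OMe, 7-OMe and 8-OMe in place, so no quinone, no hydroquinone and no selective methylation is needed, in six steps overall.

Key step: step 5

Remark: the target is achiral; the stereocentres of intermediates 4, 5, 10, 11 and 13 are racemic and all are destroyed before the end.

Step 1
Reactants: 1 3-bromofuran; 2 4-methoxybenzaldehyde
Product: 4 racemic (3-bromofuran-2-yl)(4-methoxyphenyl)methanol, via 3-bromo-2-furyllithium 3 (not isolated)
Conditions: LiN(i-Pr)2 (1.05 equiv), THF, –78 °C; then 2, –78 °C; sat. aq NH4Cl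
Reagents that add atoms: none
Why: LiN(i-Pr)2 removes the C2 proton of 3-bromofuran (flanked by ring oxygen and bromine) faster than halogen exchange or migration at –78 °C, and the 2-furyllithium adds 1,2 to the aldehyde to give the racemic carbinol, whose stereocentre is lost in step 2.

Step 2
Reactants: 4 racemic (3-bromofuran-2-yl)(4-methoxyphenyl)methanol
Product: 6 3-hydroxy-2-(4-methoxyphenyl)-4H-pyran-4-one, via 4-bromo-6-hydroxy-2H-pyran-3(6H)-one 5 (not isolated)
Conditions: NBS (1.05 equiv), NaHCO3, NaOAc, THF/H2O, 0 °C; Na2S2O3 quench, extract; then 1 M H2SO4, 1,4-dioxane/H2O, 80 °C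
Reagents that add atoms: water, O
Why: Achmatowicz rearrangement (bromonium-induced oxidative opening of the furan and closure by the carbinol oxygen) should give hemiacetal 5, in which the bromine carried in from furan C3 sits on C4 and supplies the extra oxidation level, so that hot aqueous acid brings about enolization at C2, loss of the C6 hydroxyl and exchange of bromide for water at C4 to the aromatic 3-hydroxy-4-pyranone, as in the second stage of the classical maltol synthesis from 4-halo-6-hydroxy-2H-pyran-3(6H)-ones.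

Step 3
Reactants: 6 3-hydroxy-2-(4-methoxyphenyl)-4H-pyran-4-one
Product: 7 3-(methoxymethoxy)-2-(4-methoxyphenyl)-4H-pyran-4-one
Conditions: MOMCl (1.3 equiv), i-Pr2NEt, CH2Cl2, 0 °C → rt
Reagents that add atoms: chloromethyl methyl ether, COCCl
Why: Williamson-type O-alkylation of the acidic enolic 3-hydroxyl gives the MOM ether, which should withstand lithium amides, the cold methyl triflate quench and 140 °C, and which, unlike the methyl ethers, is an acetal that mild acid removes at the end.

Step 4
Reactants: 7 3-(methoxymethoxy)-2-(4-methoxyphenyl)-4H-pyran-4-one; 8 dimethyl squarate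
Product: 11 2,3,4-trimethoxy-4-[5-(methoxymethoxy)-6-(4-methoxyphenyl)-4-oxo-4H-pyran-2-yl]cyclobut-2-en-1-one, via 6-lithiopyranone 9 (not isolated), via lithium cyclobutenolate 10 (not isolated)
Conditions: LiTMP (lithium 2,2,6,6-tetramethylpiperidide, 1.1 equiv), THF, –78 °C, 15 min; cannulate into 8 (1.2 equiv), THF, –78 °C; then MeOTf (1.5 equiv), –78 → –20 °C; aq NaHCO3
Reagents that add atoms: methyl trifluoromethanesulfonate, COS(=O)(=O)C(F)(F)F
Why: Hindered TMP-amide bases metalate chromones and 4-pyranones at the CH next to the ring oxygen (here C6, the most acidic sp2 C–H and the only one whose anion has no β-leaving group), the vinyllithium adds 1,2 to one of the two equivalent squarate carbonyls, and the tertiary alkoxide, far more nucleophilic than the neutral pyranone carbonyl, is methylated in the flask (the standard squarate addition and O-alkylation sequence).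

Step 5
Reactants: 11 2,3,4-trimethoxy-4-[5-(methoxymethoxy)-6-(4-methoxyphenyl)-4-oxo-4H-pyran-2-yl]cyclobut-2-en-1-one
Product: 14 5-hydroxy-6,7,8-trimethoxy-3-(methoxymethoxy)-2-(4-methoxyphenyl)-4H-chromen-4-one, via dienylketene 12 (not isolated), via 4aH-chromene-4,5-dione 13 (not isolated)
Conditions: p-xylene (0.01 M, degassed), 140 °C, Ar
Reagents that add atoms: none
Why: Moore-type thermal ring expansion: conrotatory 4π electrocyclic opening of 11 gives dienylketene 12, disrotatory 6π electrocyclization joins the ketene carbon to the ring CH next to the point of attachment (C5 of pyranone 7, the future C4a, so that the new bond is C4a–C5 of the flavone) to give dienone 13, and enolization of the C4a–H, which lies between two carbonyl groups, aromatizes ring A. The closest known reactions are the thermolyses of 4-aryl-, 4-furyl- and 4-alkenyl-4-methoxycyclobutenones made from dimethyl squarate, which give 4-methoxynaphthols, benzofuranols and tetra-oxygenated phenols in the same way. Ring A is closed as a six-membered ring by 6π electrocyclization of a (Z)-triene, and no stereocentre remains in 14. The step needs the pyranonyl group to rotate inward so that it ends cis to the ketene; the torquoselectivity of the opening should secure this, because the methoxy donor on the sp3 carbon rotates outward, and the wrong rotamer can only re-close to 11. Regiochemistry is fixed by connectivity: the ketene can reach only that one ring carbon, a nucleophilic enol-ether-type carbon matched to the electrophilic ketene, so the carbon that carried the methylated alkoxide becomes C8–OMe and the ketene carbonyl becomes the free, chelated C5–OH. High dilution in degassed solvent should keep the ketene from dimerizing and the new phenol from being acylated.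

Step 6
Reactants: 14 5-hydroxy-6,7,8-trimethoxy-3-(methoxymethoxy)-2-(4-methoxyphenyl)-4H-chromen-4-one
Product: 15 3,5-dihydroxy-6,7,8,4'-tetramethoxyflavone
Conditions: HCl (1.25 M in MeOH), MeOH/CH2Cl2, 40 °C
Reagents that add atoms: none
Why: Acid-catalysed acetal exchange with methanol removes the methoxymethyl group as dimethoxymethane, while the four aryl methyl ethers and the chelated 5-hydroxyl should stay untouched, and gives the target flavonol.

**Compound list**
1 | 3-bromofuran | Brc1ccoc1 | starting material
2 | 4-methoxybenzaldehyde | COc1ccc(C=O)cc1 | starting material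
3 | (3-bromofuran-2-yl)lithium | [Li]c1occc1Br | intermediate
4 | (3-bromofuran-2-yl)(4-methoxyphenyl)methanol (racemic) | COc1ccc(C(O)c2occc2Br)cc1 | intermediate
5 | 4-bromo-6-hydroxy-2-(4-methoxyphenyl)-2H-pyran-3(6H)-one (racemic, mixture of diastereomers) | COc1ccc(C2OC(O)C=C(Br)C2=O)cc1 | intermediate
6 | 3-hydroxy-2-(4-methoxyphenyl)-4H-pyran-4-one | COc1ccc(-c2occc(=O)c2O)cc1 | intermediate
7 | 3-(methoxymethoxy)-2-(4-methoxyphenyl)-4H-pyran-4-one | COCOc1c(-c2ccc(OC)cc2)occc1=O | intermediate
8 | dimethyl squarate (3,4-dimethoxycyclobut-3-ene-1,2-dione) | COC1=C(OC)C(=O)C1=O | starting material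
9 | [5-(methoxymethoxy)-6-(4-methoxyphenyl)-4-oxo-4H-pyran-2-yl]lithium | [Li]c1cc(=O)c(OCOC)c(-c2ccc(OC)cc2)o1 | intermediate
10 | lithium 2,3-dimethoxy-1-[5-(methoxymethoxy)-6-(4-methoxyphenyl)-4-oxo-4H-pyran-2-yl]-4-oxocyclobut-2-en-1-olate (racemic) | COCOc1c(-c2ccc(OC)cc2)oc(C2([O-])C(OC)=C(OC)C2=O)cc1=O.[Li+] | intermediate
11 | 2,3,4-trimethoxy-4-[5-(methoxymethoxy)-6-(4-methoxyphenyl)-4-oxo-4H-pyran-2-yl]cyclobut-2-en-1-one (racemic) | COCOc1c(-c2ccc(OC)cc2)oc(C2(OC)C(OC)=C(OC)C2=O)cc1=O | intermediate
12 | (3Z)-2,3,4-trimethoxy-4-[5-(methoxymethoxy)-6-(4-methoxyphenyl)-4-oxo-4H-pyran-2-yl]buta-1,3-dien-1-one (dienylketene) | COC(=C=O)/C(OC)=C(OC)\c1cc(=O)c(OCOC)c(-c2ccc(OC)cc2)o1 | intermediate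
13 | 6,7,8-trimethoxy-3-(methoxymethoxy)-2-(4-methoxyphenyl)-4aH-chromene-4,5-dione (racemic) | O=C1C(OC)=C(OC)C(OC)=C2OC(-c3ccc(OC)cc3)=C(OCOC)C(=O)C12 | intermediate
14 | 5-hydroxy-6,7,8-trimethoxy-3-(methoxymethoxy)-2-(4-methoxyphenyl)-4H-chromen-4-one | COCOc1c(-c2ccc(OC)cc2)oc2c(OC)c(OC)c(OC)c(O)c2c1=O | intermediate
15 | 3,5-dihydroxy-6,7,8,4'-tetramethoxyflavone | COc1ccc(-c2oc3c(OC)c(OC)c(OC)c(O)c3c(=O)c2O)cc1 | target

Total step count: 6. Longest linear sequence: 6 steps (1 → 4 → 6 → 7 → 11 → 14 → 15).

**Steps most likely to fail**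

Step 4. The base may deprotonate C5 instead of C6 (followed by opening of the pyranone), the lithiated pyranone may add to unreacted 7, or the triflate may methylate the pyranone carbonyl oxygen. The fallback attaches the squarate at the other carbon of the same double bond; it sets out from 7 and comes back at 14. Iodination at the nucleophilic α-carbon C5 (N-iodosuccinimide, MeCN, rt) would give 5-iodo-3-(methoxymethoxy)-2-(4-methoxyphenyl)-4H-pyran-4-one F1. Iodine–magnesium exchange (i-PrMgCl·LiCl, THF, –40 °C) would give [5-(methoxymethoxy)-6-(4-methoxyphenyl)-4-oxo-4H-pyran-3-yl]magnesium chloride F2, free of any regiochemical question. Addition to 8 at –78 °C and NH4Cl quench would give 4-hydroxy-2,3-dimethoxy-4-[5-(methoxymethoxy)-6-(4-methoxyphenyl)-4-oxo-4H-pyran-3-yl]cyclobut-2-en-1-one F3, with no triflate used. Thermolysis (toluene, 110 °C, Ar), in which the ketene now closes on C6 of the pyranone (numbering of 7), would give 5,8-dihydroxy-6,7-dimethoxy-3-(methoxymethoxy)-2-(4-methoxyphenyl)-4H-chromen-4-one F4. One equivalent of MeI with K2CO3 in degassed DMF should then methylate the non-chelated 8-hydroxyl to 14. This brings back one selective methylation of a hydroquinone, which is why it is only the fallback.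

Step 5. The 6π closure on the cross-conjugated pyranone double bond may be slow, so that the ketene dimerizes, is captured by the product phenol, or returns to 11 and decomposes. The fallback builds ring C on a ready-made ring A; it sets out from 2 and comes back at 15. Claisen–Schmidt condensation of 2 with the known ketone 1-(2-hydroxy-3,4,5,6-tetramethoxyphenyl)ethan-1-one F5 (KOH, EtOH, rt) would give (E)-1-(2-hydroxy-3,4,5,6-tetramethoxyphenyl)-3-(4-methoxyphenyl)prop-2-en-1-one F6. Oxidative cyclization (I2 cat., DMSO, 130 °C) would give 5,6,7,8-tetramethoxy-2-(4-methoxyphenyl)-4H-chromen-4-one F7. Epoxidation of the C2=C3 bond with dimethyldioxirane (acetone/CH2Cl2, 0 °C) and acid-induced opening of the epoxide (cat. TsOH) would give 3-hydroxy-5,6,7,8-tetramethoxy-2-(4-methoxyphenyl)-4H-chromen-4-one F8. Selective cleavage of the 5-methyl ether peri to the carbonyl (BCl3, CH2Cl2, –78 → 0 °C) would give 15.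

Step 2. Oxidation of the less electron-rich bromofuran may stall, or in hot acid the hemiacetal may open and condense (loss of the pyran ring, cyclopentenone formation) faster than bromide is exchanged for water. The fallback makes the pyranone by cycloaddition and aromatizes it by a mild oxidation; it sets out from 2 and comes back at 6. Hetero-Diels–Alder reaction of 2 with (E)-1-methoxy-3-(trimethylsilyloxy)buta-1,3-diene (ZnCl2, THF, rt) would give 6-methoxy-2-(4-methoxyphenyl)-4-(trimethylsilyloxy)-3,6-dihydro-2H-pyran F9. Treatment with CF3CO2H would give 2-(4-methoxyphenyl)-2,3-dihydro-4H-pyran-4-one F10. Hydroxylation of its kinetic enolate at C3 (LiN(SiMe3)2, THF, –78 °C; then 3-phenyl-2-(phenylsulfonyl)oxaziridine) would give 3-hydroxy-2-(4-methoxyphenyl)-2,3-dihydro-4H-pyran-4-one F11. Oxidation of the ketol (Dess–Martin periodinane, CH2Cl2) should give a 3,4-dione that enolizes at once to the aromatic hydroxypyranone 6.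

**Further compounds**
F1 | step 4 | 5-iodo-3-(methoxymethoxy)-2-(4-methoxyphenyl)-4H-pyran-4-one | COCOc1c(-c2ccc(OC)cc2)occ(I)c1=O
F2 | step 4 | [5-(methoxymethoxy)-6-(4-methoxyphenyl)-4-oxo-4H-pyran-3-yl]magnesium chloride | COCOc1c(-c2ccc(OC)cc2)occ([Mg]Cl)c1=O
F3 | step 4 | 4-hydroxy-2,3-dimethoxy-4-[5-(methoxymethoxy)-6-(4-methoxyphenyl)-4-oxo-4H-pyran-3-yl]cyclobut-2-en-1-one (racemic) | COCOc1c(-c2ccc(OC)cc2)occ(C2(O)C(OC)=C(OC)C2=O)c1=O
F4 | step 4 | 5,8-dihydroxy-6,7-dimethoxy-3-(methoxymethoxy)-2-(4-methoxyphenyl)-4H-chromen-4-one | COCOc1c(-c2ccc(OC)cc2)oc2c(O)c(OC)c(OC)c(O)c2c1=O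
F5 | step 5 | 1-(2-hydroxy-3,4,5,6-tetramethoxyphenyl)ethan-1-one | CC(=O)c1c(O)c(OC)c(OC)c(OC)c1OC
F6 | step 5 | (E)-1-(2-hydroxy-3,4,5,6-tetramethoxyphenyl)-3-(4-methoxyphenyl)prop-2-en-1-one | COc1ccc(/C=C/C(=O)c2c(O)c(OC)c(OC)c(OC)c2OC)cc1
F7 | step 5 | 5,6,7,8-tetramethoxy-2-(4-methoxyphenyl)-4H-chromen-4-one | COc1ccc(-c2cc(=O)c3c(OC)c(OC)c(OC)c(OC)c3o2)cc1
F8 | step 5 | 3-hydroxy-5,6,7,8-tetramethoxy-2-(4-methoxyphenyl)-4H-chromen-4-one | COc1ccc(-c2oc3c(OC)c(OC)c(OC)c(OC)c3c(=O)c2O)cc1
F9 | step 2 | 6-methoxy-2-(4-methoxyphenyl)-4-(trimethylsilyloxy)-3,6-dihydro-2H-pyran (racemic, mixture of diastereomers) | COc1ccc(C2CC(O[Si](C)(C)C)=CC(OC)O2)cc1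
F10 | step 2 | 2-(4-methoxyphenyl)-2,3-dihydro-4H-pyran-4-one (racemic) | COc1ccc(C2CC(=O)C=CO2)cc1
F11 | step 2 | 3-hydroxy-2-(4-methoxyphenyl)-2,3-dihydro-4H-pyran-4-one (racemic, relative configuration of no consequence) | COc1ccc(C2OC=CC(=O)C2O)cc1
A1 | direct plan | 2,5-dimethoxyphenol | COc1ccc(OC)c(O)c1
A2 | direct plan | 2-(benzyloxy)-1-(2-hydroxy-3,6-dimethoxyphenyl)ethan-1-one | COc1ccc(OC)c(C(=O)COCc2ccccc2)c1O
A3 | direct plan | 4-methoxybenzoic anhydride | COc1ccc(C(=O)OC(=O)c2ccc(OC)cc2)cc1
A4 | direct plan | 3-(benzyloxy)-5,8-dimethoxy-2-(4-methoxyphenyl)-4H-chromen-4-one | COc1ccc(-c2oc3c(OC)ccc(OC)c3c(=O)c2OCc2ccccc2)cc1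
A5 | direct plan | 3-(benzyloxy)-2-(4-methoxyphenyl)-4H-chromene-4,5,8-trione | COc1ccc(-c2oc3c(c(=O)c2OCc2ccccc2)C(=O)C=CC3=O)cc1
A6 | direct plan | 3-(benzyloxy)-6,7-dimethoxy-2-(4-methoxyphenyl)-4H-chromene-4,5,8-trione | COc1ccc(-c2oc3c(c(=O)c2OCc2ccccc2)C(=O)C(OC)=C(OC)C3=O)cc1
A7 | direct plan | 3-(benzyloxy)-5,8-dihydroxy-6,7-dimethoxy-2-(4-methoxyphenyl)-4H-chromen-4-one | COc1ccc(-c2oc3c(O)c(OC)c(OC)c(O)c3c(=O)c2OCc2ccccc2)cc1
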